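(The earlier runs and the new flask come from a simulation for substances that don't exist; noise was put on by code.)

A one-step first-order reaction puts the same share of its charge into product at a given time, whatever the charge. These flasks do not.

| flask | starting material | product | time |
|---|---|---|---|
| spring | 0.150 M |  |  |
| dawn | 0.0600 M |  |  |
| summer | 0.450 M |  |  |
| winter | 0.150 M | 0.0450 M |  |
| dusk | 0.150 M |  | 56 h |

- spring run (time / h: [product] / M): 2.8: 0.0160; 5.6: 0.0374; 8.4: 0.0530; 11: 0.0627; 14: 0.0719
- dawn run (time / h: [product] / M): 2.8: 0.0069; 5.6: 0.0168; 8.4: 0.0251; 11: 0.0300; 14: 0.0351
- summer run (time / h: [product] / M): 2.8: 0.0394; 5.6: 0.0827; 8.4: 0.1112; 11: 0.1297; 14: 0.1428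
- winter run (time / h: [product] / M): 2.8: 0.0613; 5.6: 0.0809; 8.4: 0.0975; 11: 0.1085; 14: 0.1164

(scatter of a reading: 4 × 10⁻⁴ M)

- the power of [starting material] that the first rate follows, about the charge of the spring run; measure it at two percent of starting material made into product (one fixed amount of product, the same in the runs compared)
- product in the dusk run at 56 h, as a share of the starting material charged
- which of these the readings show (the product decays / the product binds the substrate / two substrates go astray together / the product speeds the reaction)

At 14 h the share f of the charge made into product is 58.5% in dawn, 47.9% in spring and 31.7% in summer, so it is lower in spring than in dawn and lower again in summer. Winter makes 0.0714 M beyond its added product, and spring makes 0.0719 M, so I set product aside. I take a first-order path to product beside a loss of two starting material together. Then, with w the first-order clock running from zero to 1, the same in each flask at one time: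

f = ln(1 + x·w) / x

The end state is w = 1. Here x grows with the charge, and summer has 3.00 times the x of spring. Equal clocks at 14 h, with y = e^(x·f) for spring, give:

3.00(y − 1) = y·y − 1

This uses the fact that 3.00 times the summer share is twice the spring share. The root that counts is y = 2, so:

x = ln(2) / f = 1.45

I call x the crowding number: loss rate over product rate at the charge of spring and dusk, a selectivity factor at the charge. The spring clock then reads 0.692. The dusk time is 4.00 such spans, so:

w = 0.991, f = 61.5%

The weak link is the pair of runs behind x. Dawn was not used, and its x is 0.578. Its clock at 14 h reads 0.696, so x stands.

The forecast says 62%, order 0.55, and two substrates go astray together, on the ground that “Fractional yield falls as the charge rises”. Its share is higher than mine.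

The dusk flask gives 62.8% at 56 h.

    starting material ⇌ intermediate (0.2174 h⁻¹, 0.1973 h⁻¹)
    intermediate → product (0.2556 h⁻¹)
    2 starting material → homo dimer (0.6516 M⁻¹ h⁻¹)

About the spring charge, the first rate follows starting material with order 0.59, and the readings show two substrates go astray together. Where equal product has been made, winter runs at 1.0 of the spring rate. Now dawn: half of its charge needs a clock of 0.580. Spring, with its x, reads 0.574 at 11 h, so I look to dawn near that time. The dawn flask comes to half of its charge at 10.9 h.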